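## Retrosynthetic overview
1. Target 19 comes from hydrogenolysis of tris-benzyl ether 18. The diarylmethane CH2 comes from deoxygenation of carbinol 17, made from aldehyde 14 and an aryl Grignard reagent.
2. Aldehyde 14 comes from resorcylate ester 10. The hydrogen-bonded 2-OH lets the 4-OH be benzylated first and the 2-OH methylated second, and the ester then becomes CHO.
3. Resorcylate 10 comes from aromatisation of cyclohexenone 9. Compound 9 comes from intermolecular Michael addition of dimethyl malonate 7 to enone 6 (key C–C bond), followed by ring-closing Claisen condensation.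
4. Enone 6 comes from Wittig olefination of aldehyde 4, which is made from dihydrocoumarin 1.
5. Ring order: both outer benzene rings are bought. Only the central ring is built (closed in step 5, aromatised in step 6).

Assumption: the target SMILES contains no stereocentre and no double-bond geometry, so the compound is achiral and no enantiomer has to be set. The stereocentres of 8, 9 and 17 are racemic and are erased later.

## Route

Step 1
Reactants: 1 dihydrocoumarin (chroman-2-one)
Product: 2 2-(3-hydroxypropyl)phenol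
Conditions: LiAlH4 (1.2 equiv), THF, 0 °C to rt; then 1 M HCl
Reagents that add atoms: none
Why: LiAlH4 reduction of the lactone opens it to the phenol and the primary alcohol, and nothing else in the molecule is reducible.

Step 2
Reactants: 2 2-(3-hydroxypropyl)phenol
Product: 3 3-[2-(benzyloxy)phenyl]propan-1-ol
Conditions: BnBr (1.05 equiv), K2CO3 (1.5 equiv), acetone, reflux
Reagents that add atoms: benzyl bromide, BrCc1ccccc1
Why: In this Williamson ether synthesis K2CO3 deprotonates only the phenol and not the aliphatic alcohol, so benzylation is chemoselective.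

Step 3
Reactants: 3 3-[2-(benzyloxy)phenyl]propan-1-ol
Product: 4 3-[2-(benzyloxy)phenyl]propanal
Conditions: TEMPO (10 mol %), PhI(OAc)2 (1.1 equiv), CH2Cl2, rt
Reagents that add atoms: none
Why: The anhydrous TEMPO/PhI(OAc)2 oxidation of a primary alcohol stops at the aldehyde and leaves the aryl benzyl ether untouched.

Step 4
Reactants: 4 3-[2-(benzyloxy)phenyl]propanal; 5 1-(triphenylphosphoranylidene)propan-2-one
Product: 6 (E)-6-[2-(benzyloxy)phenyl]hex-3-en-2-one
Conditions: 5 (1.2 equiv), CH2Cl2, reflux, 16 h
Reagents that add atoms: none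
Why: Wittig olefination with a stabilised ylide gives the E-enone under neutral conditions that do not enolise the aldehyde.

Step 5
Reactants: 6 (E)-6-[2-(benzyloxy)phenyl]hex-3-en-2-one; 7 dimethyl malonate
Product: 9 methyl 6-{2-[2-(benzyloxy)phenyl]ethyl}-2-hydroxy-4-oxocyclohex-2-ene-1-carboxylate (racemic), via Michael adduct 8 (not isolated)
Conditions: 7 (1.2 equiv), NaOMe (1.2 equiv), MeOH, reflux, 4 h; then aq HCl to pH 3
Reagents that add atoms: none
Why: Intermolecular Michael addition of sodiomalonate to the enone β-carbon is followed by Claisen (Dieckmann) closure of the methyl ketone enolate onto one ester, driven by deprotonation of the vinylogous acid formed; the two new stereocentres (racemic, mostly trans) are erased in step 6.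

Step 6
Reactants: 9 methyl 6-{2-[2-(benzyloxy)phenyl]ethyl}-2-hydroxy-4-oxocyclohex-2-ene-1-carboxylate
Product: 10 methyl 6-{2-[2-(benzyloxy)phenyl]ethyl}-2,4-dihydroxybenzoate
Conditions: I2 (20 mol %), DMSO, 80 °C, 12 h
Reagents that add atoms: none
Why: Iodine-catalysed oxidative aromatisation with DMSO as terminal oxidant removes two hydrogens from the dihydroresorcylate, and it is mild enough to keep the methyl ester and the benzyl ether while erasing both stereocentres.

Step 7
Reactants: 10 methyl 6-{2-[2-(benzyloxy)phenyl]ethyl}-2,4-dihydroxybenzoate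
Product: 11 methyl 4-(benzyloxy)-6-{2-[2-(benzyloxy)phenyl]ethyl}-2-hydroxybenzoate
Conditions: BnBr (1.05 equiv), K2CO3 (1.2 equiv), acetone, reflux
Reagents that add atoms: benzyl bromide, BrCc1ccccc1
Why: In this regioselective Williamson etherification the 2-OH is tied up in a hydrogen bond to the ester carbonyl, so one equivalent of BnBr takes the free and more acidic 4-OH.

Step 8
Reactants: 11 methyl 4-(benzyloxy)-6-{2-[2-(benzyloxy)phenyl]ethyl}-2-hydroxybenzoate
Product: 12 methyl 4-(benzyloxy)-6-{2-[2-(benzyloxy)phenyl]ethyl}-2-methoxybenzoate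
Conditions: MeI (3 equiv), K2CO3 (3 equiv), DMF, 50 °C
Reagents that add atoms: methyl iodide, CI
Why: Williamson methylation with excess MeI in a dipolar aprotic solvent forces alkylation of the only remaining, chelated phenol.

Step 9
Reactants: 12 methyl 4-(benzyloxy)-6-{2-[2-(benzyloxy)phenyl]ethyl}-2-methoxybenzoate
Product: 13 (4-(benzyloxy)-6-{2-[2-(benzyloxy)phenyl]ethyl}-2-methoxyphenyl)methanol
Conditions: LiAlH4 (2 equiv), THF, 0 °C to reflux; then H2O quench, filtration
Reagents that add atoms: none
Why: In this LiAlH4 ester reduction the small hydride overcomes the di-ortho hindrance, the ethers are inert, and the non-acidic work-up protects the electron-rich benzylic alcohol.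

Step 10
Reactants: 13 (4-(benzyloxy)-6-{2-[2-(benzyloxy)phenyl]ethyl}-2-methoxyphenyl)methanol
Product: 14 4-(benzyloxy)-6-{2-[2-(benzyloxy)phenyl]ethyl}-2-methoxybenzaldehyde
Conditions: activated MnO2 (15 equiv), CH2Cl2, rt
Reagents that add atoms: none
Why: MnO2 oxidation is selective for the electron-rich benzylic alcohol and cannot over-oxidise it under neutral conditions.

Step 11
Reactants: 14 4-(benzyloxy)-6-{2-[2-(benzyloxy)phenyl]ethyl}-2-methoxybenzaldehyde; 15 1-(benzyloxy)-4-bromobenzene
Product: 17 (4-(benzyloxy)-6-{2-[2-(benzyloxy)phenyl]ethyl}-2-methoxyphenyl)[4-(benzyloxy)phenyl]methanol (racemic), via 4-(benzyloxy)phenylmagnesium bromide 16 (not isolated)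
Conditions: 15 (1.5 equiv), Mg, I2 crystal, THF, reflux; then 14, THF, 0 °C to rt; sat. aq NH4Cl
Reagents that add atoms: magnesium, [Mg] (kept only in 16)
Why: Grignard addition to a non-enolisable aldehyde is clean 1,2-addition, and the new carbinol stereocentre is racemic and is removed in step 12.

Step 12
Reactants: 17 (4-(benzyloxy)-6-{2-[2-(benzyloxy)phenyl]ethyl}-2-methoxyphenyl)[4-(benzyloxy)phenyl]methanol
Product: 18 5-(benzyloxy)-1-{2-[2-(benzyloxy)phenyl]ethyl}-2-[4-(benzyloxy)benzyl]-3-methoxybenzene
Conditions: Et3SiH (3 equiv), TFA (5 equiv), CH2Cl2, 0 °C, 30 min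
Reagents that add atoms: none
Why: In this ionic hydrogenation (Kursanov–Parnes) TFA ionises the doubly benzylic alcohol to a cation stabilised by three alkoxy groups, and excess silane traps it faster than the unactivated position of the pendant ring can attack.

Step 13
Reactants: 18 5-(benzyloxy)-1-{2-[2-(benzyloxy)phenyl]ethyl}-2-[4-(benzyloxy)benzyl]-3-methoxybenzene
Product: 19 3-[2-(2-hydroxyphenyl)ethyl]-4-[(4-hydroxyphenyl)methyl]-5-methoxyphenol (target)
Conditions: H2 (1 atm), 10 % Pd/C, EtOAc/MeOH 1:1, rt
Reagents that add atoms: none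
Why: Catalytic hydrogenolysis cleaves the three aryl benzyl ethers, while the methyl ether and the diarylmethane and bibenzyl C–C bonds are inert.

## Compound list
1 | dihydrocoumarin (chroman-2-one) | O=C1CCc2ccccc2O1 | starting material
2 | 2-(3-hydroxypropyl)phenol | OCCCc1ccccc1O | intermediate
3 | 3-[2-(benzyloxy)phenyl]propan-1-ol | OCCCc1ccccc1OCc1ccccc1 | intermediate
4 | 3-[2-(benzyloxy)phenyl]propanal | O=CCCc1ccccc1OCc1ccccc1 | intermediate
5 | 1-(triphenylphosphoranylidene)propan-2-one | CC(=O)C=P(c1ccccc1)(c1ccccc1)c1ccccc1 | starting material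
6 | (E)-6-[2-(benzyloxy)phenyl]hex-3-en-2-one | CC(=O)/C=C/CCc1ccccc1OCc1ccccc1 | intermediate
7 | dimethyl malonate | COC(=O)CC(=O)OC | starting material
8 | Michael adduct: dimethyl 2-{1-[2-(benzyloxy)phenyl]-5-oxohexan-3-yl}propanedioate (racemic) | COC(=O)C(C(=O)OC)C(CCc1ccccc1OCc1ccccc1)CC(C)=O | intermediate (not isolated)
9 | methyl 6-{2-[2-(benzyloxy)phenyl]ethyl}-2-hydroxy-4-oxocyclohex-2-ene-1-carboxylate (racemic, mostly trans) | COC(=O)C1C(O)=CC(=O)CC1CCc1ccccc1OCc1ccccc1 | intermediate
10 | methyl 6-{2-[2-(benzyloxy)phenyl]ethyl}-2,4-dihydroxybenzoate | COC(=O)c1c(O)cc(O)cc1CCc1ccccc1OCc1ccccc1 | intermediate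
11 | methyl 4-(benzyloxy)-6-{2-[2-(benzyloxy)phenyl]ethyl}-2-hydroxybenzoate | COC(=O)c1c(O)cc(OCc2ccccc2)cc1CCc1ccccc1OCc1ccccc1 | intermediate
12 | methyl 4-(benzyloxy)-6-{2-[2-(benzyloxy)phenyl]ethyl}-2-methoxybenzoate | COC(=O)c1c(OC)cc(OCc2ccccc2)cc1CCc1ccccc1OCc1ccccc1 | intermediate
13 | (4-(benzyloxy)-6-{2-[2-(benzyloxy)phenyl]ethyl}-2-methoxyphenyl)methanol | COc1cc(OCc2ccccc2)cc(CCc2ccccc2OCc2ccccc2)c1CO | intermediate
14 | 4-(benzyloxy)-6-{2-[2-(benzyloxy)phenyl]ethyl}-2-methoxybenzaldehyde | COc1cc(OCc2ccccc2)cc(CCc2ccccc2OCc2ccccc2)c1C=O | intermediate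
15 | 1-(benzyloxy)-4-bromobenzene | Brc1ccc(OCc2ccccc2)cc1 | starting material
16 | 4-(benzyloxy)phenylmagnesium bromide | Br[Mg]c1ccc(OCc2ccccc2)cc1 | intermediate (not isolated)
17 | (4-(benzyloxy)-6-{2-[2-(benzyloxy)phenyl]ethyl}-2-methoxyphenyl)[4-(benzyloxy)phenyl]methanol (racemic) | COc1cc(OCc2ccccc2)cc(CCc2ccccc2OCc2ccccc2)c1C(O)c1ccc(OCc2ccccc2)cc1 | intermediate
18 | 5-(benzyloxy)-1-{2-[2-(benzyloxy)phenyl]ethyl}-2-[4-(benzyloxy)benzyl]-3-methoxybenzene | COc1cc(OCc2ccccc2)cc(CCc2ccccc2OCc2ccccc2)c1Cc1ccc(OCc2ccccc2)cc1 | intermediate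
19 | 3-[2-(2-hydroxyphenyl)ethyl]-4-[(4-hydroxyphenyl)methyl]-5-methoxyphenol | COc1cc(O)cc(CCc2ccccc2O)c1Cc1ccc(O)cc1 | target

## Totals and risks
Total step count: 13. Longest linear sequence: 13 steps (1 to 19); the Grignard reagent is made in the pot of step 11.

**Step 6 is the most likely to fail.** The risks are iodination of the very electron-rich product ring, a stalled reaction, or partial loss of the ester. The fallback sets out from 9 and comes back at 11, replacing halogen-mediated dehydrogenation by a selenoxide elimination on a pre-benzylated ring.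
- Compound 9 is condensed with benzyl alcohol (cat. TsOH, benzene, Dean–Stark) at the less hindered carbonyl. This gives methyl 4-(benzyloxy)-6-{2-[2-(benzyloxy)phenyl]ethyl}-2-oxocyclohex-3-ene-1-carboxylate F1.
- The β-keto ester carbon is selenenylated with PhSeCl/pyridine in CH2Cl2 at 0 °C. This gives methyl 4-(benzyloxy)-6-{2-[2-(benzyloxy)phenyl]ethyl}-2-oxo-1-(phenylselanyl)cyclohex-3-ene-1-carboxylate F2.
- H2O2 oxidises F2 to methyl 1-(benzeneseleninyl)-4-(benzyloxy)-6-{2-[2-(benzyloxy)phenyl]ethyl}-2-oxocyclohex-3-ene-1-carboxylate F3.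
- F3 undergoes syn-elimination towards the neighbouring C–H at room temperature and enolises to 11, so step 7 is no longer needed.
- Any ester exchange with benzyl alcohol is harmless, because step 9 reduces either ester to 13.

**Step 5 is second.** The risks are γ-deprotonation or oligomerisation of the enone and retro-Michael reaction before ring closure. The fallback sets out from 4 and comes back at 9, exchanging the roles of donor and acceptor.
- Aldehyde 4 reacts with methyl (triphenylphosphoranylidene)acetate in CH2Cl2 to give methyl (E)-5-[2-(benzyloxy)phenyl]pent-2-enoate F4.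
- Methyl acetoacetate and NaOMe in refluxing MeOH add to F4 in a Michael reaction. This gives dimethyl 2-acetyl-3-{2-[2-(benzyloxy)phenyl]ethyl}pentanedioate F5, which is not isolated.
- The acetyl methyl group of F5 closes onto the distal ester in a Claisen condensation, which gives the same 9 after acidification.

**Step 12 is third.** The risks are Friedel–Crafts closure of the cation onto the pendant ring to a seven-membered ring, or acid-induced loss or migration of a benzyl group. The fallback sets out from 17 and comes back at 19. Carbinol 17 is hydrogenated directly (H2, 10 % Pd/C, EtOH/AcOH, rt). This removes the doubly benzylic hydroxyl and all three benzyl ethers in one heterogeneous operation without a free cation. Compound 18 is bypassed and no compound outside the list is made (none F0).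

## Further compounds
F1 | step 6 | methyl 4-(benzyloxy)-6-{2-[2-(benzyloxy)phenyl]ethyl}-2-oxocyclohex-3-ene-1-carboxylate | COC(=O)C1C(=O)C=C(OCc2ccccc2)CC1CCc1ccccc1OCc1ccccc1
F2 | step 6 | methyl 4-(benzyloxy)-6-{2-[2-(benzyloxy)phenyl]ethyl}-2-oxo-1-(phenylselanyl)cyclohex-3-ene-1-carboxylate | COC(=O)C1([Se]c2ccccc2)C(=O)C=C(OCc2ccccc2)CC1CCc1ccccc1OCc1ccccc1
F3 | step 6 | methyl 1-(benzeneseleninyl)-4-(benzyloxy)-6-{2-[2-(benzyloxy)phenyl]ethyl}-2-oxocyclohex-3-ene-1-carboxylate | COC(=O)C1([Se](=O)c2ccccc2)C(=O)C=C(OCc2ccccc2)CC1CCc1ccccc1OCc1ccccc1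
F4 | step 5 | methyl (E)-5-[2-(benzyloxy)phenyl]pent-2-enoate | COC(=O)/C=C/CCc1ccccc1OCc1ccccc1
F5 | step 5 | dimethyl 2-acetyl-3-{2-[2-(benzyloxy)phenyl]ethyl}pentanedioate | COC(=O)CC(CCc1ccccc1OCc1ccccc1)C(C(C)=O)C(=O)OC
F0 | step 12 | none | none
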